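## Retrosynthetic overview

1. Target ⇒ acyclic (R)-configured (E,E)-trienol acetate with all 22 carbons in place. One proton-initiated cascade forms ring A (C4–C5), then ring B (C9–C10), then the oxocane (C8–O15, capture of the C8 cation).
2. Trienol acetate ⇒ aldehyde ⇒ 2-substituted allyl acetate. Asymmetric hydroformylation makes C14–C15 and sets C13.
3. Allyl acetate ⇒ (2E,6E)-farnesyl bromide + methallyl alcohol. Dianion alkylation makes C11–C12; the acetate of the target is the only protecting group used.

Assumption: labdane numbering is used; the biosynthesis is taken as proton-initiated bicyclisation of a geranylgeranyl-type chain to the labdan-8-yl cation, capture of that cation by the C15 oxygen, and C16 oxygenation/acetylation; catalysts and ligands are bought and not counted as steps.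

## Route

Step 1
Reactants: 1 (2E,6E)-farnesyl bromide; 2 2-methylprop-2-en-1-ol (methallyl alcohol)
Product: 4 (5E,9E)-6,10,14-trimethyl-2-methylidenepentadeca-5,9,13-trien-1-ol, via dilithiated methallyl alcohol 3 (not isolated)
Conditions: 2 (1.5 equiv), n-BuLi (3 equiv), TMEDA, Et2O/hexane, 0 °C → rt; then 1, THF, −78 → 0 °C; H2O
Reagents that add atoms: none
Why: Alkoxide-directed allylic lithiation gives the C,O-dianion, whose carbon terminus displaces the primary allylic bromide (SN2 dianion alkylation) to forge C11–C12 without touching the two E-alkenes; no stereocentre is formed.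

Step 2
Reactants: 4 (5E,9E)-6,10,14-trimethyl-2-methylidenepentadeca-5,9,13-trien-1-ol
Product: 5 [(5E,9E)-6,10,14-trimethyl-2-methylidenepentadeca-5,9,13-trien-1-yl] acetate
Conditions: Ac2O, pyridine, DMAP (cat.), CH2Cl2, 0 °C → rt
Reagents that add atoms: acetic anhydride, CC(=O)OC(C)=O
Why: DMAP-catalysed O-acylation of the primary alcohol installs the acetate of the target, which from here on also keeps O16 from acting as a nucleophile; no stereocentre is involved.

Step 3
Reactants: 5 [(5E,9E)-6,10,14-trimethyl-2-methylidenepentadeca-5,9,13-trien-1-yl] acetate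
Product: 6 [(2R,5E,9E)-6,10,14-trimethyl-2-(2-oxoethyl)pentadeca-5,9,13-trien-1-yl] acetate
Conditions: Rh(acac)(CO)2 (1 mol %), chiral phosphine–phosphoramidite ligand (YanPhos type; enantiomer that gives 13R), CO/H2 1:1 (10 bar), toluene, 70 °C
Reagents that add atoms: carbon monoxide, [C-]#[O+]
Why: Rh-catalysed asymmetric hydroformylation of a 1,1-disubstituted alkene puts the formyl group on the unsubstituted terminus (Keulemans rule), so C13 is created when Rh–H delivers hydride to one enantioface under ligand control (13R), while the trisubstituted alkenes are inert and the acetate cannot β-eliminate from the primary Rh-alkyl.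

Step 4
Reactants: 6 [(2R,5E,9E)-6,10,14-trimethyl-2-(2-oxoethyl)pentadeca-5,9,13-trien-1-yl] acetate
Product: 7 [(2R,5E,9E)-2-(2-hydroxyethyl)-6,10,14-trimethylpentadeca-5,9,13-trien-1-yl] acetate
Conditions: NaBH4, THF/H2O, 0 °C, 15 min
Reagents that add atoms: none
Why: Borohydride reduction takes only the aldehyde (ester and alkenes untouched) and the cold, brief reaction avoids 1,4-acyl migration, so C13 (R) is carried through unchanged.

Step 5
Reactants: 7 [(2R,5E,9E)-2-(2-hydroxyethyl)-6,10,14-trimethylpentadeca-5,9,13-trien-1-yl] acetate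
Product: 8 (5S,8R,9R,10S,13R)-8,15-epoxylabdan-16-yl acetate (target)
Conditions: chiral confined imidodiphosphorimidate (IDPi) Brønsted acid (5 mol %; enantiomer that converts (3E,7E)-homofarnesol into (−)-ambrox), (CF3)3COH, 0.02 M, 0 °C
Reagents that add atoms: none
Why: Proposed new method: the confined chiral acid protonates the terminal alkene with the triene folded chair–chair, so C4–C5 and C9–C10 form by anti additions across the two E-alkenes (trans-decalin, 5S,9R,10S, catalyst-controlled absolute sense), and the tertiary C8 cation, held as an ion pair in a non-nucleophilic fluoroalcohol, is captured by the only free hydroxyl (O15) on the less hindered α face, anti to the new C9–C10 bond and away from the axial C10 methyl, closing the trans-diequatorially fused oxocane (8R), while alkenes formed by E1 loss can be re-protonated to the same cation; the closest known reaction type is the proton-initiated polyene cyclisation terminated by a hydroxyl that gives five- and six-membered ethers (homofarnesol to ambrox), and the eight-membered closure is the unprecedented part.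

## Compound list

1 | (2E,6E)-farnesyl bromide | CC(C)=CCC/C(C)=C/CC/C(C)=C/CBr | starting material
2 | 2-methylprop-2-en-1-ol (methallyl alcohol) | CC(=C)CO | starting material
3 | dilithiated methallyl alcohol (lithium 2-(lithiomethyl)prop-2-en-1-olate) | [Li]CC(=C)CO[Li] | intermediate
4 | (5E,9E)-6,10,14-trimethyl-2-methylidenepentadeca-5,9,13-trien-1-ol | CC(C)=CCC/C(C)=C/CC/C(C)=C/CCC(=C)CO | intermediate
5 | [(5E,9E)-6,10,14-trimethyl-2-methylidenepentadeca-5,9,13-trien-1-yl] acetate | CC(C)=CCC/C(C)=C/CC/C(C)=C/CCC(=C)COC(C)=O | intermediate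
6 | [(2R,5E,9E)-6,10,14-trimethyl-2-(2-oxoethyl)pentadeca-5,9,13-trien-1-yl] acetate | CC(C)=CCC/C(C)=C/CC/C(C)=C/CC[C@H](CC=O)COC(C)=O | intermediate
7 | [(2R,5E,9E)-2-(2-hydroxyethyl)-6,10,14-trimethylpentadeca-5,9,13-trien-1-yl] acetate | CC(C)=CCC/C(C)=C/CC/C(C)=C/CC[C@H](CCO)COC(C)=O | intermediate
8 | (5S,8R,9R,10S,13R)-8,15-epoxylabdan-16-yl acetate (8α-O, 8β-CH3, trans-decalin, oxocane C8–O–C15–C14–C13–C12–C11–C9, CH2OAc on C13) | CC(=O)OC[C@H]1CCO[C@]2(C)CC[C@H]3C(C)(C)CCC[C@]3(C)[C@H]2CC1 | target

## Step count and risks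

Total step count: 5. Longest linear sequence: 5 steps (1 → 4 → 5 → 6 → 7 → 8).

**Most likely to fail, in order:**

**Step 5.** The eight-membered closure may lose to E1 deprotonation of the C8 cation. The fallback sets out from 7 and comes back at 8. The catalyst-controlled bicyclisation is then used only for the decalin: its E1 products are the bicyclic alkenols (13R)-15-hydroxylabd-8(17)-en-16-yl acetate F1 and the endocyclic isomer (13R)-15-hydroxylabd-7-en-16-yl acetate F2, both with the ring stereocentres already set. The mixture is closed to the oxocane by a different mechanism, cobalt-hydride hydrogen-atom transfer with radical–polar crossover (Co(salen) cat., N-fluoro-2,4,6-trimethylpyridinium triflate, PhSiH3, CH2Cl2, 0 °C, 5 mM). Hydrogen adds to C17 of F1 or C7 of F2, both give the same tertiary C8 radical, and after oxidation at cobalt O15 displaces from the α face to give 8. Precedent for this hydroalkoxylation reaches seven-membered rings, so the oxocane is an extension.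

**Step 3.** Enantioselectivity on a 2-alkyl allyl acetate may be insufficient, or the alkene may isomerise. A shortfall in ee shows up after step 5 as the C13 epimer, not as the enantiomer. The fallback sets out from 5 and comes back at 7, and sets C13 by enzymatic desymmetrisation.
- 9-BBN adds selectively to the 1,1-disubstituted alkene of 5 to give the borane [(5E,9E)-2-(9-borabicyclo[3.3.1]nonan-9-ylmethyl)-6,10,14-trimethylpentadeca-5,9,13-trien-1-yl] acetate F3.
- NaOH/H2O2 oxidises the C–B bond and cleaves the acetate to give the prochiral diol 2-[(3E,7E)-4,8,12-trimethyltrideca-3,7,11-trien-1-yl]propane-1,3-diol F4.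
- A lipase (Amano PS or PPL, vinyl acetate; screened for the required arm) acetylates one enantiotopic CH2OH to give [(2R,5E,9E)-2-(hydroxymethyl)-6,10,14-trimethylpentadeca-5,9,13-trien-1-yl] acetate F5.
- Dess–Martin oxidation gives the aldehyde [(2S,5E,9E)-2-formyl-6,10,14-trimethylpentadeca-5,9,13-trien-1-yl] acetate F6, used at once because it can lose acetic acid.
- Non-basic Takai–Lombardo methylenation (Zn, CH2Br2, TiCl4) gives [(2R,5E,9E)-2-ethenyl-6,10,14-trimethylpentadeca-5,9,13-trien-1-yl] acetate F7.
- 9-BBN adds to the vinyl group to give the borane [(2S,5E,9E)-2-[2-(9-borabicyclo[3.3.1]nonan-9-yl)ethyl]-6,10,14-trimethylpentadeca-5,9,13-trien-1-yl] acetate F8, and NaBO3 oxidation gives 7.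

**Step 1.** The dianion is a hard allyllithium, so SN2′ attack, Wurtz-type homocoupling or incomplete dilithiation can cut the yield. The fallback sets out from 1 and comes back at 4, and builds C13 as a ketone carbon. Sodium ethyl acetoacetate is alkylated with 1 to give ethyl (4E,8E)-2-acetyl-5,9,13-trimethyltetradeca-4,8,12-trienoate F9. Saponification and decarboxylation give (5E,9E)-6,10,14-trimethylpentadeca-5,9,13-trien-2-one (farnesylacetone) F10. Corey–Chaykovsky methylenation (Me3S+ I−, n-BuLi, THF) gives the epoxide 2-methyl-2-[(3E,7E)-4,8,12-trimethyltrideca-3,7,11-trien-1-yl]oxirane F11. Lithium diethylamide then isomerises the epoxide to the allylic alcohol by removing a proton from the methyl group, which gives 4.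

## Further compounds

F1 | step 5 | (13R)-15-hydroxylabd-8(17)-en-16-yl acetate | CC(=O)OC[C@@H](CCO)CC[C@H]1C(=C)CC[C@H]2C(C)(C)CCC[C@]12C
F2 | step 5 | (13R)-15-hydroxylabd-7-en-16-yl acetate | CC(=O)OC[C@@H](CCO)CC[C@H]1C(C)=CC[C@H]2C(C)(C)CCC[C@]12C
F3 | step 3 | [(5E,9E)-2-(9-borabicyclo[3.3.1]nonan-9-ylmethyl)-6,10,14-trimethylpentadeca-5,9,13-trien-1-yl] acetate | CC(C)=CCC/C(C)=C/CC/C(C)=C/CCC(CB1C2CCCC1CCC2)COC(C)=O
F4 | step 3 | 2-[(3E,7E)-4,8,12-trimethyltrideca-3,7,11-trien-1-yl]propane-1,3-diol | CC(C)=CCC/C(C)=C/CC/C(C)=C/CCC(CO)CO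
F5 | step 3 | [(2R,5E,9E)-2-(hydroxymethyl)-6,10,14-trimethylpentadeca-5,9,13-trien-1-yl] acetate | CC(C)=CCC/C(C)=C/CC/C(C)=C/CC[C@H](CO)COC(C)=O
F6 | step 3 | [(2S,5E,9E)-2-formyl-6,10,14-trimethylpentadeca-5,9,13-trien-1-yl] acetate | CC(C)=CCC/C(C)=C/CC/C(C)=C/CC[C@H](C=O)COC(C)=O
F7 | step 3 | [(2R,5E,9E)-2-ethenyl-6,10,14-trimethylpentadeca-5,9,13-trien-1-yl] acetate | CC(C)=CCC/C(C)=C/CC/C(C)=C/CC[C@H](C=C)COC(C)=O
F8 | step 3 | [(2S,5E,9E)-2-[2-(9-borabicyclo[3.3.1]nonan-9-yl)ethyl]-6,10,14-trimethylpentadeca-5,9,13-trien-1-yl] acetate | CC(C)=CCC/C(C)=C/CC/C(C)=C/CC[C@H](CCB1C2CCCC1CCC2)COC(C)=O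
F9 | step 1 | ethyl (4E,8E)-2-acetyl-5,9,13-trimethyltetradeca-4,8,12-trienoate | CC(C)=CCC/C(C)=C/CC/C(C)=C/CC(C(C)=O)C(=O)OCC
F10 | step 1 | (5E,9E)-6,10,14-trimethylpentadeca-5,9,13-trien-2-one | CC(C)=CCC/C(C)=C/CC/C(C)=C/CCC(C)=O
F11 | step 1 | 2-methyl-2-[(3E,7E)-4,8,12-trimethyltrideca-3,7,11-trien-1-yl]oxirane | CC(C)=CCC/C(C)=C/CC/C(C)=C/CCC1(C)CO1
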